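The molecule is cut at the bond between C2 of ring A (the pentyl-bearing 4-pyranone) and the adjacent methine. The key step joins both pyranone halves in one base-free operation: a Liebeskind–Srogl coupling of a 2-methylthio-pyranone with an alkenylstannane, in which the future methine is the internal carbon of a silyl-protected 2-stannyl allylic alcohol. It exploits that C2 of ring A is the β-carbon of the vinylogous ester O1–C2=C3–C4=O, so its C–S bond is activated, and that the methine is α to the later ketone. Hydroxyl-directed hydrogenation then sets this stereocentre, an Evans aldol sets the other, and the ketone is unveiled last.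

Key step: step 13

Remark: the acyclic di- and triketone intermediates are handled as mixtures of tautomers and of epimers at carbons that later become sp2 ring carbons; their SMILES leave these centres undefined.

Step 1
Reactants: 1 pentan-3-one
Product: 3 2-methyl-1,1-bis(methylsulfanyl)pent-1-en-3-one, via dilithium ketene dithiolate 2 (not isolated)
Conditions: LiN(SiMe3)2 (2.1 equiv), CS2, THF, −78 to 0 °C; then MeI (2.2 equiv), rt
Reagents that add atoms: carbon disulfide S=C=S; iodomethane CI
Why: The lithium enolate should add to CS2 and, after a second deprotonation, the ene-1,1-dithiolate is S-methylated twice to the α-oxo ketene dithioacetal (ketene dithioacetal synthesis from a ketone); no stereocentre is formed.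

Step 2
Reactants: 3 2-methyl-1,1-bis(methylsulfanyl)pent-1-en-3-one; 4 hexanoyl chloride
Product: 6 2,4-dimethyl-1,1-bis(methylsulfanyl)dec-1-ene-3,5-dione, via lithium enolate 5 (not isolated)
Conditions: LiN(SiMe3)2 (2.1 equiv), THF, −78 °C; then 4, −78 to 0 °C
Reagents that add atoms: none
Why: Kinetic deprotonation can only occur at the ethyl CH2, and C-acylation of this enolate by the acid chloride should give the 1,3-diketone, the second equivalent of base absorbing its acidic proton (Claisen-type enolate acylation).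

Step 3
Reactants: 6 2,4-dimethyl-1,1-bis(methylsulfanyl)dec-1-ene-3,5-dione
Product: 7 3,5-dimethyl-2-(methylsulfanyl)-6-pentyl-4H-pyran-4-one
Conditions: CF3CO2H, CH2Cl2, 0 °C to rt
Reagents that add atoms: none
Why: Under acid the enol oxygen of the hexanoyl ketone should add to the bis(methylsulfanyl) carbon in a 6-endo conjugate addition, and loss of methanethiol leaves the 2-methylsulfanyl-4-pyranone (addition–elimination ring closure of an α-oxo ketene dithioacetal).

Step 4
Reactants: 8 acrolein (prop-2-enal)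
Product: 10 2-bromoprop-2-enal (2-bromoacrolein), via 2,3-dibromopropanal 9 (not isolated)
Conditions: Br2, CH2Cl2, −78 °C; then Et3N, −78 to 0 °C; used at once
Reagents that add atoms: bromine BrBr
Why: Bromine should add across the C=C bond and triethylamine then removes HBr from the α-bromo aldehyde in an E1cB-type elimination (bromination–dehydrobromination).

Step 5
Reactants: 11 (R)-4-benzyl-3-propanoyl-1,3-oxazolidin-2-one; 10 2-bromoprop-2-enal
Product: 13 (R)-4-benzyl-3-[(2R,3R)-4-bromo-3-hydroxy-2-methylpent-4-enoyl]-1,3-oxazolidin-2-one, via dibutylboron Z-enolate 12 (not isolated)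
Conditions: Bu2BOTf, Et3N, CH2Cl2, −78 to 0 °C; then 10, −78 to 0 °C
Reagents that add atoms: none
Why: Evans syn aldol: the Z-boron enolate should react through a closed chair transition state on the face opposite the benzyl group of the (R)-auxiliary, which sets the 2R and 3R centres (methyl and hydroxyl syn).

Step 6
Reactants: 13 (R)-4-benzyl-3-[(2R,3R)-4-bromo-3-hydroxy-2-methylpent-4-enoyl]-1,3-oxazolidin-2-one
Product: 14 (R)-4-benzyl-3-[(2R,3R)-4-bromo-3-[(tert-butyldimethylsilyl)oxy]-2-methylpent-4-enoyl]-1,3-oxazolidin-2-one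
Conditions: TBSOTf, 2,6-lutidine, CH2Cl2, −78 to 0 °C
Reagents that add atoms: tert-butyldimethylsilyl trifluoromethanesulfonate CC(C)(C)[Si](C)(C)OS(=O)(=O)C(F)(F)F
Why: The silyl triflate with a hindered pyridine base should silylate the secondary allylic alcohol without touching the imide or the alkenyl bromide (silyl ether protection).

Step 7
Reactants: 14 (R)-4-benzyl-3-[(2R,3R)-4-bromo-3-[(tert-butyldimethylsilyl)oxy]-2-methylpent-4-enoyl]-1,3-oxazolidin-2-one
Product: 15 (2S,3R)-4-bromo-3-[(tert-butyldimethylsilyl)oxy]-2-methylpent-4-en-1-ol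
Conditions: LiBH4, MeOH (1 equiv), THF, 0 °C
Reagents that add atoms: none
Why: Borohydride should cleave the exocyclic imide carbonyl to the primary alcohol and release the auxiliary without enolisation, so the α-centre is kept (reductive removal of an oxazolidinone auxiliary).

Step 8
Reactants: 15 (2S,3R)-4-bromo-3-[(tert-butyldimethylsilyl)oxy]-2-methylpent-4-en-1-ol
Product: 16 (2R,3R)-4-bromo-3-[(tert-butyldimethylsilyl)oxy]-2-methylpent-4-enal
Conditions: Dess–Martin periodinane, pyridine, CH2Cl2, 0 °C to rt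
Reagents that add atoms: none
Why: Buffered hypervalent-iodine oxidation should give the α-branched aldehyde without epimerisation (Dess–Martin oxidation).

Step 9
Reactants: 16 (2R,3R)-4-bromo-3-[(tert-butyldimethylsilyl)oxy]-2-methylpent-4-enal; 17 4-methylheptane-3,5-dione
Product: 19 (8S,9R)-10-bromo-9-[(tert-butyldimethylsilyl)oxy]-7-hydroxy-4,6,8-trimethylundec-10-ene-3,5-dione (mixture at C4, C6 and C7), via dilithium dienediolate 18 (not isolated)
Conditions: 17, LiN(iPr)2 (2 equiv), THF, −78 to 0 °C; then 16, −78 °C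
Reagents that add atoms: none
Why: The 1,3-diketone dianion should react with the aldehyde only at its terminal, more basic carbon (dianion aldol addition); the three new centres are of no consequence because they later become sp2 or carbonyl carbons.

Step 10
Reactants: 19 (8S,9R)-10-bromo-9-[(tert-butyldimethylsilyl)oxy]-7-hydroxy-4,6,8-trimethylundec-10-ene-3,5-dione
Product: 20 (8R,9R)-10-bromo-9-[(tert-butyldimethylsilyl)oxy]-4,6,8-trimethylundec-10-ene-3,5,7-trione (mixture at C4 and C6)
Conditions: Dess–Martin periodinane, pyridine, CH2Cl2, rt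
Reagents that add atoms: none
Why: The secondary alcohol should be oxidised to the 1,3,5-triketone under buffered, non-basic conditions that keep the C8 centre (Dess–Martin oxidation).

Step 11
Reactants: 20 (8R,9R)-10-bromo-9-[(tert-butyldimethylsilyl)oxy]-4,6,8-trimethylundec-10-ene-3,5,7-trione
Product: 21 2-[(2R,3R)-4-bromo-3-[(tert-butyldimethylsilyl)oxy]pent-4-en-2-yl]-6-ethyl-3,5-dimethyl-4H-pyran-4-one
Conditions: PPh3, CCl4, THF, rt
Reagents that add atoms: none
Why: Triphenylphosphine/CCl4 should activate an enol oxygen of the triketone so that the distal enol oxygen closes the six-membered ring with loss of Ph3PO, a mild dehydrative cyclisation to the 4-pyranone (ring B) that leaves the silyl ether and the side-chain centres intact.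

Step 12
Reactants: 21 2-[(2R,3R)-4-bromo-3-[(tert-butyldimethylsilyl)oxy]pent-4-en-2-yl]-6-ethyl-3,5-dimethyl-4H-pyran-4-one
Product: 22 2-[(2R,3R)-3-[(tert-butyldimethylsilyl)oxy]-4-(trimethylstannyl)pent-4-en-2-yl]-6-ethyl-3,5-dimethyl-4H-pyran-4-one
Conditions: Me3SnSnMe3, Pd(PPh3)4 (5 mol %), toluene, 90 °C
Reagents that add atoms: hexamethylditin C[Sn](C)(C)[Sn](C)(C)C
Why: Zerovalent palladium should insert into the alkenyl C–Br bond and take a Me3Sn group from the distannane (palladium-catalysed stannylation of an alkenyl bromide).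

Step 13
Reactants: 22 2-[(2R,3R)-3-[(tert-butyldimethylsilyl)oxy]-4-(trimethylstannyl)pent-4-en-2-yl]-6-ethyl-3,5-dimethyl-4H-pyran-4-one; 7 3,5-dimethyl-2-(methylsulfanyl)-6-pentyl-4H-pyran-4-one
Product: 23 2-[(3R,4R)-3-[(tert-butyldimethylsilyl)oxy]-4-(6-ethyl-3,5-dimethyl-4-oxo-4H-pyran-2-yl)pent-1-en-2-yl]-3,5-dimethyl-6-pentyl-4H-pyran-4-one
Conditions: Pd(PPh3)4 (10 mol %), Cu(O2CC6H3(OH)CH3) (monovalent copper 3-methylsalicylate, 2 equiv), THF, 50 °C
Reagents that add atoms: none
Why: Zerovalent palladium should insert into the C2–S bond of the vinylogous thioester 7, helped by the monovalent copper carboxylate, which binds the thiolate and at the same time takes the alkenyl group from tin and passes it to palladium; reductive elimination then forms the bond between C2 of ring A and the alkenyl carbon that becomes the methine. The closest known reaction type is the Liebeskind–Srogl coupling of heteroaromatic and vinylogous methyl thioethers with organostannanes. No ring is closed and no stereocentre is formed in this step; the methine centre is set in step 15 by the allylic hydroxyl, and the two existing centres are not touched. The step needs chemoselectivity for the C–S and C–Sn bonds over the acidic lateral C–H bonds of both pyranones, the silyl ether and the two enone systems. This is secured by the base-free, neutral conditions and by the activation of the C2–S bond as the β-position of the O1–C2=C3–C4=O system.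

Step 14
Reactants: 23 2-[(3R,4R)-3-[(tert-butyldimethylsilyl)oxy]-4-(6-ethyl-3,5-dimethyl-4-oxo-4H-pyran-2-yl)pent-1-en-2-yl]-3,5-dimethyl-6-pentyl-4H-pyran-4-one
Product: 24 2-[(3R,4R)-4-(6-ethyl-3,5-dimethyl-4-oxo-4H-pyran-2-yl)-3-hydroxypent-1-en-2-yl]-3,5-dimethyl-6-pentyl-4H-pyran-4-one
Conditions: HF·pyridine, pyridine, THF, 0 °C to rt
Reagents that add atoms: none
Why: Buffered fluoride should cleave the secondary silyl ether to the free allylic alcohol needed for direction, without a base that could move the double bond (fluoride desilylation).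

Step 15
Reactants: 24 2-[(3R,4R)-4-(6-ethyl-3,5-dimethyl-4-oxo-4H-pyran-2-yl)-3-hydroxypent-1-en-2-yl]-3,5-dimethyl-6-pentyl-4H-pyran-4-one
Product: 25 2-[(2R,3R,4R)-4-(6-ethyl-3,5-dimethyl-4-oxo-4H-pyran-2-yl)-3-hydroxypentan-2-yl]-3,5-dimethyl-6-pentyl-4H-pyran-4-one
Conditions: H2 (about 50 bar), [Rh(nbd)(dppb)]BF4 (10 mol %), CH2Cl2, rt
Reagents that add atoms: none
Why: The cationic monovalent rhodium catalyst should bind the hydroxyl and the 1,1-disubstituted alkene and deliver hydrogen from the hydroxyl face of the conformer with least allylic 1,2-strain, giving the new methyl anti to OH, i.e. the (R)-methine (hydroxyl-directed hydrogenation).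

Step 16
Reactants: 25 2-[(2R,3R,4R)-4-(6-ethyl-3,5-dimethyl-4-oxo-4H-pyran-2-yl)-3-hydroxypentan-2-yl]-3,5-dimethyl-6-pentyl-4H-pyran-4-one
Product: 26 (2S,4S)-2-(6-ethyl-3,5-dimethyl-4-oxo-4H-pyran-2-yl)-4-(3,5-dimethyl-4-oxo-6-pentyl-4H-pyran-2-yl)pentan-3-one (CNP0268096.3)
Conditions: Dess–Martin periodinane, pyridine, CH2Cl2, 0 °C
Reagents that add atoms: none
Why: Buffered Dess–Martin oxidation should convert the carbinol into the ketone without a base able to enolise the two now doubly activated methines, whose descriptors change from R to S only through the CIP rank of the new carbonyl.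

Compound list
1 | pentan-3-one | CCC(=O)CC | starting material
2 | dilithium 2-methyl-3-oxopent-1-ene-1,1-bis(thiolate) | CCC(=O)C(C)=C(S[Li])S[Li] | intermediate
3 | 2-methyl-1,1-bis(methylsulfanyl)pent-1-en-3-one | CCC(=O)C(C)=C(SC)SC | intermediate
4 | hexanoyl chloride | CCCCCC(Cl)=O | starting material
5 | lithium 4-methyl-5,5-bis(methylsulfanyl)penta-2,4-dien-3-olate | CC=C(O[Li])C(C)=C(SC)SC | intermediate
6 | 2,4-dimethyl-1,1-bis(methylsulfanyl)dec-1-ene-3,5-dione | CCCCCC(=O)C(C)C(=O)C(C)=C(SC)SC | intermediate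
7 | 3,5-dimethyl-2-(methylsulfanyl)-6-pentyl-4H-pyran-4-one | CCCCCc1oc(SC)c(C)c(=O)c1C | intermediate
8 | acrolein (prop-2-enal) | C=CC=O | starting material
9 | 2,3-dibromopropanal | O=CC(Br)CBr | intermediate
10 | 2-bromoprop-2-enal | C=C(Br)C=O | intermediate
11 | (R)-4-benzyl-3-propanoyl-1,3-oxazolidin-2-one | CCC(=O)N1[C@H](Cc2ccccc2)COC1=O | starting material
12 | dibutylboron (Z)-enolate of 11 | C/C=C(\OB(CCCC)CCCC)N1[C@H](Cc2ccccc2)COC1=O | intermediate
13 | (R)-4-benzyl-3-[(2R,3R)-4-bromo-3-hydroxy-2-methylpent-4-enoyl]-1,3-oxazolidin-2-one | C=C(Br)[C@H](O)[C@@H](C)C(=O)N1[C@H](Cc2ccccc2)COC1=O | intermediate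
14 | (R)-4-benzyl-3-[(2R,3R)-4-bromo-3-[(tert-butyldimethylsilyl)oxy]-2-methylpent-4-enoyl]-1,3-oxazolidin-2-one | C=C(Br)[C@H](O[Si](C)(C)C(C)(C)C)[C@@H](C)C(=O)N1[C@H](Cc2ccccc2)COC1=O | intermediate
15 | (2S,3R)-4-bromo-3-[(tert-butyldimethylsilyl)oxy]-2-methylpent-4-en-1-ol | C=C(Br)[C@H](O[Si](C)(C)C(C)(C)C)[C@@H](C)CO | intermediate
16 | (2R,3R)-4-bromo-3-[(tert-butyldimethylsilyl)oxy]-2-methylpent-4-enal | C=C(Br)[C@H](O[Si](C)(C)C(C)(C)C)[C@@H](C)C=O | intermediate
17 | 4-methylheptane-3,5-dione | CCC(=O)C(C)C(=O)CC | starting material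
18 | dilithium 4-methylhepta-2,4-diene-3,5-diolate (alkene geometry not defined) | CC=C(O[Li])C(C)=C(O[Li])CC | intermediate
19 | (8S,9R)-10-bromo-9-[(tert-butyldimethylsilyl)oxy]-7-hydroxy-4,6,8-trimethylundec-10-ene-3,5-dione | C=C(Br)[C@H](O[Si](C)(C)C(C)(C)C)[C@@H](C)C(O)C(C)C(=O)C(C)C(=O)CC | intermediate
20 | (8R,9R)-10-bromo-9-[(tert-butyldimethylsilyl)oxy]-4,6,8-trimethylundec-10-ene-3,5,7-trione | C=C(Br)[C@H](O[Si](C)(C)C(C)(C)C)[C@@H](C)C(=O)C(C)C(=O)C(C)C(=O)CC | intermediate
21 | 2-[(2R,3R)-4-bromo-3-[(tert-butyldimethylsilyl)oxy]pent-4-en-2-yl]-6-ethyl-3,5-dimethyl-4H-pyran-4-one | C=C(Br)[C@H](O[Si](C)(C)C(C)(C)C)[C@@H](C)c1oc(CC)c(C)c(=O)c1C | intermediate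
22 | 2-[(2R,3R)-3-[(tert-butyldimethylsilyl)oxy]-4-(trimethylstannyl)pent-4-en-2-yl]-6-ethyl-3,5-dimethyl-4H-pyran-4-one | C=C([Sn](C)(C)C)[C@H](O[Si](C)(C)C(C)(C)C)[C@@H](C)c1oc(CC)c(C)c(=O)c1C | intermediate
23 | 2-[(3R,4R)-3-[(tert-butyldimethylsilyl)oxy]-4-(6-ethyl-3,5-dimethyl-4-oxo-4H-pyran-2-yl)pent-1-en-2-yl]-3,5-dimethyl-6-pentyl-4H-pyran-4-one | C=C(c1oc(CCCCC)c(C)c(=O)c1C)[C@H](O[Si](C)(C)C(C)(C)C)[C@@H](C)c1oc(CC)c(C)c(=O)c1C | intermediate
24 | 2-[(3R,4R)-4-(6-ethyl-3,5-dimethyl-4-oxo-4H-pyran-2-yl)-3-hydroxypent-1-en-2-yl]-3,5-dimethyl-6-pentyl-4H-pyran-4-one | C=C(c1oc(CCCCC)c(C)c(=O)c1C)[C@H](O)[C@@H](C)c1oc(CC)c(C)c(=O)c1C | intermediate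
25 | 2-[(2R,3R,4R)-4-(6-ethyl-3,5-dimethyl-4-oxo-4H-pyran-2-yl)-3-hydroxypentan-2-yl]-3,5-dimethyl-6-pentyl-4H-pyran-4-one | CCCCCc1oc([C@H](C)[C@H](O)[C@@H](C)c2oc(CC)c(C)c(=O)c2C)c(C)c(=O)c1C | intermediate
26 | (2S,4S)-2-(6-ethyl-3,5-dimethyl-4-oxo-4H-pyran-2-yl)-4-(3,5-dimethyl-4-oxo-6-pentyl-4H-pyran-2-yl)pentan-3-one | CCCCCc1oc([C@H](C)C(=O)[C@@H](C)c2oc(CC)c(C)c(=O)c2C)c(C)c(=O)c1C | target

Total step count: 16. Longest linear sequence: 13 steps (steps 4 to 16, from acrolein 8).

Steps most likely to fail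

Step 13. Transmetalation between two hindered partners may be slow, so that protodestannylation and homocoupling of the stannane take over. The polarity of the union can then be reversed. The fallback sets out from pentan-3-one 1, hexanoyl chloride 4 and bromide 21. Condensation of 1 with tert-butoxybis(dimethylamino)methane should give the enaminone (E)-1-(dimethylamino)-2-methylpent-1-en-3-one F1. Deprotonation with LiN(SiMe3)2 (THF, −78 °C) gives lithium 5-(dimethylamino)-4-methylpenta-2,4-dien-3-olate F2, which is acylated by 4 to 1-(dimethylamino)-2,4-dimethyldec-1-ene-3,5-dione F3. CF3CO2H closes F3, with loss of dimethylamine, to 3,5-dimethyl-2-pentyl-4H-pyran-4-one F4. Zincation of its only ring C–H with TMPZnCl·LiCl gives (3,5-dimethyl-4-oxo-6-pentyl-4H-pyran-2-yl)zinc chloride F5, and Negishi coupling with 21 (Pd(OAc)2, SPhos, THF) comes back to the route at 23.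

Step 15. Facial selectivity may be poor, or the allylic alcohol may isomerise to the ketone, which would scramble the new centre. The centre can then be set by the catalyst instead of the substrate. The fallback sets out from silyl ether 23. Asymmetric hydrogenation of the 1,1-disubstituted alkene with a chiral iridium phosphinooxazoline complex, [Ir(cod)(tBu-PHOX)]B[C6H3(CF3)2]4 (the ligand enantiomer that gives the (R)-methine), H2, CH2Cl2, should give 2-[(2R,3R,4R)-3-[(tert-butyldimethylsilyl)oxy]-4-(6-ethyl-3,5-dimethyl-4-oxo-4H-pyran-2-yl)pentan-2-yl]-3,5-dimethyl-6-pentyl-4H-pyran-4-one F6. HF·pyridine then comes back to the route at 25.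

Step 11. While the triketone is enolised, the silyloxy group may be lost by β-elimination or the α-centre may epimerise. The ring can then be closed at the alcohol oxidation level, so that the free triketone 20 is never formed. The fallback sets out from hydroxy diketone 19. CF3CO2H should induce hemiketal formation between the hydroxyl and the distal ketone, and dehydration gives the dihydropyranone 2-[(2S,3R)-4-bromo-3-[(tert-butyldimethylsilyl)oxy]pent-4-en-2-yl]-6-ethyl-3,5-dimethyl-2,3-dihydro-4H-pyran-4-one F7. Dehydrogenation with DDQ (dioxane, 80 °C) comes back to the route at 21.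

Further compounds
F1 | step 13 | (E)-1-(dimethylamino)-2-methylpent-1-en-3-one | CN(C)/C=C(\C)C(=O)CC
F2 | step 13 | lithium 5-(dimethylamino)-4-methylpenta-2,4-dien-3-olate | CC=C(O[Li])/C(C)=C/N(C)C
F3 | step 13 | 1-(dimethylamino)-2,4-dimethyldec-1-ene-3,5-dione | CN(C)/C=C(\C)C(=O)C(C)C(=O)CCCCC
F4 | step 13 | 3,5-dimethyl-2-pentyl-4H-pyran-4-one | CCCCCc1occ(C)c(=O)c1C
F5 | step 13 | (3,5-dimethyl-4-oxo-6-pentyl-4H-pyran-2-yl)zinc chloride | CCCCCc1oc([Zn]Cl)c(C)c(=O)c1C
F6 | step 15 | 2-[(2R,3R,4R)-3-[(tert-butyldimethylsilyl)oxy]-4-(6-ethyl-3,5-dimethyl-4-oxo-4H-pyran-2-yl)pentan-2-yl]-3,5-dimethyl-6-pentyl-4H-pyran-4-one | CCCCCc1oc([C@H](C)[C@H](O[Si](C)(C)C(C)(C)C)[C@@H](C)c2oc(CC)c(C)c(=O)c2C)c(C)c(=O)c1C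
F7 | step 11 | 2-[(2S,3R)-4-bromo-3-[(tert-butyldimethylsilyl)oxy]pent-4-en-2-yl]-6-ethyl-3,5-dimethyl-2,3-dihydro-4H-pyran-4-one | C=C(Br)[C@H](O[Si](C)(C)C(C)(C)C)[C@@H](C)C1OC(CC)=C(C)C(=O)C1C
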